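Numbering follows the heavy atoms of the target SMILES (C1 to C26). Ring A is C6–C11, ring B the δ-lactone C9/C10/C12/O14/C15/C16, ring C is C16/C17/C19/C20/C24/C23, ring D is C20/O21/C22/C23/C24. The plan rests on quaternary C24 (two methyl groups) of ring C: it lies between oxygen-bearing C20 and C23, and C23 is β to the C17 ketone, so C23–C24 is the bond of a tertiary radical to an enone.
Side chain and ring A: C2–C3 comes from carbonylation of the enol triflate of a C6 acetyl group, C6–C11 from an intramolecular Michael addition, C10=C11 from Mannich methylenation, and C8–C9 from organocopper addition to the unsaturated spirolactone. A 2-siloxydiene cycloaddition would follow the para rule and put its oxygen on C7, not C6.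
Ring B: acrylate ring-closing metathesis (C9=C10). Ring D: oxa-Michael addition of the C22 hydroxyl to C20 of the ring C enone.
Spiro centre C16: hydroxymethylation (C15) of a temporary cis-fused γ-lactone that ties the C9 carboxyl to the C22 oxygen, so that C23 dictates C16.
Ring C: hydrogen-atom-transfer radical 6-endo cyclisation of an acyclic alkylidene β-keto ester built from methyl acetoacetate, methacrolein and benzyloxyacetaldehyde. Rings form in the order C, D, B, A.

Key step: step 6

Assumption: (S)-BINOL is taken to give the 5S aldol 7, by analogy with the usual sense of induction of BINOL–titanium catalysts with aromatic and α,β-unsaturated aldehydes; if the sense is opposite, (R)-BINOL is used.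
Remark: centres that are mixtures and are erased later (C9 and C17 in 17, C17 in 18, C10 in 25 and 26) are left undefined in the SMILES.

Step 1
Reactants: 1 methyl acetoacetate
Product: 2 methyl 3-(trimethylsilyloxy)but-2-enoate (E/Z mixture)
Conditions: Me3SiCl, Et3N, hexane, rt
Reagents that add atoms: chlorotrimethylsilane, C[Si](C)(C)Cl
Why: Soft enolisation and O-silylation of the β-keto ester give the silyl enol ether that masks the acidic C16 position for the following γ-deprotonation; no stereocentre is formed.

Step 2
Reactants: 2 methyl 3-(trimethylsilyloxy)but-2-enoate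
Product: 4 1-methoxy-1,3-bis(trimethylsilyloxy)buta-1,3-diene, via lithium dienolate 3 (not isolated)
Conditions: LiN(iPr)2, THF, –78 °C; Me3SiCl, –78 to 0 °C
Reagents that add atoms: chlorotrimethylsilane, C[Si](C)(C)Cl; lithium diisopropylamide, [Li+].CC(C)[N-]C(C)C (in 3 only)
Why: Kinetic γ-deprotonation of the vinylogous ester and O-silylation of the dienolate give the bis(silyl) dienol ether, the usual γ-nucleophilic equivalent of acetoacetate; no stereocentre is formed.

Step 3
Reactants: 4 1-methoxy-1,3-bis(trimethylsilyloxy)buta-1,3-diene; 5 methacrolein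
Product: 7 methyl (5S)-5-hydroxy-6-methyl-3-oxohept-6-enoate, via bis(silyl) aldol adduct 6 (not isolated)
Conditions: (S)-BINOL (10 mol %), Ti(OiPr)4 (10 mol %), 4 Å MS, THF, –78 °C to rt; then 1 M HCl, THF, 0 °C
Reagents that add atoms: none
Why: Catalytic enantioselective vinylogous Mukaiyama aldol addition: the diene reacts through its terminal carbon (C19) at the aldehyde carbonyl, the chiral BINOL–titanium complex differentiates the aldehyde faces and sets C20 as S, and dilute acid then removes both silyl groups.

Step 4
Reactants: 7 methyl (5S)-5-hydroxy-6-methyl-3-oxohept-6-enoate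
Product: 8 methyl (5S)-5-(tert-butyldimethylsilyloxy)-6-methyl-3-oxohept-6-enoate
Conditions: tBuMe2SiCl, imidazole, DMF, rt
Reagents that add atoms: tert-butylchlorodimethylsilane, CC(C)(C)[Si](C)(C)Cl
Why: Standard silylation of the secondary allylic alcohol under mild base spares the β-hydroxy ketone from elimination and installs the bulky group that later steers the radical closure; C20 is untouched.

Step 5
Reactants: 8 methyl (5S)-5-(tert-butyldimethylsilyloxy)-6-methyl-3-oxohept-6-enoate; 9 benzyloxyacetaldehyde
Product: 10 methyl (2Z,5S)-2-[2-(benzyloxy)ethylidene]-5-(tert-butyldimethylsilyloxy)-6-methyl-3-oxohept-6-enoate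
Conditions: piperidine (10 mol %), AcOH (10 mol %), 4 Å MS, CH2Cl2, 0 °C to rt; chromatographic separation of the Z isomer
Reagents that add atoms: none
Why: Knoevenagel condensation under piperidinium acetate catalysis; the Z isomer (C22 cis to the ester, trans to C17) should prevail because the ketone stays conjugated while the ester twists, and the E isomer can be re-equilibrated under the same catalyst.

Step 6
Reactants: 10 methyl (2Z,5S)-2-[2-(benzyloxy)ethylidene]-5-(tert-butyldimethylsilyloxy)-6-methyl-3-oxohept-6-enoate
Product: 11 ring C β-keto ester, methyl 6-[(benzyloxy)methyl]-4-(tert-butyldimethylsilyloxy)-5,5-dimethyl-2-oxocyclohexane-1-carboxylate (silyloxy at C20 and benzyloxymethyl at C23 cis; C16 labile, drawn with the ester trans to the C23 substituent)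
Conditions: Fe(acac)3 (30 mol %), PhSiH3 (2.5 equiv), EtOH (0.02 M), 60 °C
Reagents that add atoms: none
Why: Fe(acac)3 and PhSiH3 in ethanol generate an iron hydride that transfers a hydrogen atom to the terminal CH2 of the electron-rich 1,1-disubstituted alkene, which creates the second methyl group and the tertiary, nucleophilic C24 radical; this radical adds to C23, and the resulting C16 radical, stabilised by ketone and ester, is reduced by divalent iron and protonated by the solvent. The closest known reaction type is the iron-mediated reductive olefin coupling (hydrogen-atom-transfer Giese addition), used here intramolecularly. Ring C closes 6-endo-trig, because both acceptor groups sit on C16 and polarise the alkene towards attack at C23, whereas 5-exo attack at fully substituted C16 would join two quaternary carbons and leave an unstabilised radical. The new centre C23 is controlled by C20: in the chair-like transition state the bulky silyloxy group lies equatorial and anti to the forming bond, and the Z geometry puts C22 (trans to C17) equatorial as well, which gives the 1,3-cis relation that ring D needs. The step needs chemoselective hydrogen-atom transfer (secured by the electronic gap between the donor alkene and the doubly activated alkene) and a geometrically pure Z acceptor (the E isomer would place C22 axial and lead to the trans series). C16 is formed as a labile keto–enol centre and is fixed only in step 8.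

Step 7
Reactants: 11 ring C β-keto ester
Product: 13 cis-fused keto γ-lactone 5-(tert-butyldimethylsilyloxy)-4,4-dimethylhexahydroisobenzofuran-1,7-dione (lactone C=O is C9 and lactone CH2 is C22), via hydroxy keto ester 12 (not isolated)
Conditions: H2 (1 atm), Pd/C, EtOAc, rt; filter; DMAP (20 mol %), toluene, 90 °C
Reagents that add atoms: none
Why: Hydrogenolysis of the benzyl ether and DMAP-catalysed transesterification of the β-keto ester: labile C16 equilibrates through the enol so that the γ-lactone closes cis-fused, base rather than acid is used to avoid dehydrative closure onto the C17 ketone, and chromatography here removes any C20/C23-trans material, which would otherwise lower the enantiomeric purity after step 10.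

Step 8
Reactants: 13 cis-fused keto γ-lactone
Product: 14 7a-(hydroxymethyl) keto γ-lactone (C15 on C16, trans to C22; lactone still cis-fused)
Conditions: 37% aq. HCHO, KHCO3 (20 mol %), THF, 0 °C to rt
Reagents that add atoms: formaldehyde, C=O
Why: Base-catalysed aldol addition of a β-dicarbonyl compound to formaldehyde (hydroxymethylation): the enolate of the cis-bicycle is attacked on the convex face, syn to H23 and anti to quaternary C24, the only face that keeps the γ-lactone cis-fused, so C15 ends trans to C22 and the spiro centre C16 is set by C23.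

Step 9
Reactants: 14 7a-(hydroxymethyl) keto γ-lactone
Product: 15 pivalate of 14 (C15–O–COtBu)
Conditions: tBuCOCl, pyridine, DMAP (cat.), CH2Cl2, 0 °C to rt
Reagents that add atoms: pivaloyl chloride, CC(C)(C)C(=O)Cl
Why: Acylation of the primary alcohol blocks retro-aldol loss of formaldehyde during the next, basic step, and the ester is removed without an extra operation in step 11.

Step 10
Reactants: 15 pivalate
Product: 16 enone γ-lactone pivalate (C19=C20 conjugated with the C17 ketone)
Conditions: DBU, toluene, 60 °C
Reagents that add atoms: none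
Why: E1cB elimination of the β-silyloxy group (C16 is quaternary, so only C19 can be deprotonated) gives the enone; C20 has served as control element for C23 and is re-created in step 13, and the alkene makes the C17 oxygen allylic, which allows its selective re-oxidation.

Step 11
Reactants: 16 enone γ-lactone pivalate
Product: 17 lactol triol 7a-(hydroxymethyl)-4,4-dimethyl-1,3,3a,4,7,7a-hexahydroisobenzofuran-1,7-diol (mixture at C9 and C17)
Conditions: iBu2AlH (7 equiv), CH2Cl2, –78 °C; aq. potassium sodium tartrate
Reagents that add atoms: none
Why: Low-temperature iBu2AlH reduction stops the lactone at the lactol, reduces the enone 1,2 to the allylic alcohol and cleaves the pivalate; the new carbinol centres C9 and C17 are mixtures and are both erased later.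

Step 12
Reactants: 17 lactol triol
Product: 18 vinyl triol (2-hydroxy-5,5-dimethyl-1-vinylcyclohex-3-ene-1,6-diyl)dimethanol (vinyl on C16 cis to the C22 hydroxymethyl on C23)
Conditions: Ph3PCH3Br, KOtBu, THF, 0 °C to rt
Reagents that add atoms: methyltriphenylphosphonium bromide, C[P+](c1ccccc1)(c1ccccc1)c1ccccc1.[Br-]
Why: Wittig methylenation of the lactol through its open hydroxy aldehyde form turns C9 into the vinyl group and frees the C22 hydroxyl; a non-stabilised ylide is chosen so that fast olefination outruns retro-aldol cleavage and leaves no acceptor for the liberated alcohol.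

Step 13
Reactants: 18 vinyl triol
Product: 20 rings C and D, 2-(hydroxymethyl)-8,8-dimethyl-2-vinyl-6-oxabicyclo[3.2.1]octan-3-one, via hydroxy enone 19 (not isolated)
Conditions: MnO2, CH2Cl2, rt; filter; camphorsulfonic acid (5 mol %), CH2Cl2, rt
Reagents that add atoms: none
Why: Chemoselective MnO2 oxidation of the only allylic alcohol, then acid-catalysed intramolecular oxa-Michael addition (5-exo-trig): C22, squeezed between quaternary C16 and C24, stands pseudo-axial over the enone, so its hydroxyl can reach C20 only from its own face, which closes ring D and re-creates C20 as S under control of C23.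

Step 14
Reactants: 20 hydroxymethyl ketone (rings C and D)
Product: 21 acrylate ester of 20 (C15–O–CO–CH=CH2)
Conditions: acryloyl chloride, iPr2NEt, DMAP (cat.), CH2Cl2, –20 to 0 °C
Reagents that add atoms: acryloyl chloride, C=CC(=O)Cl
Why: Acylation of the one remaining hydroxyl group (neopentyl C15–OH) under mild amine base should be faster than retro-aldol cleavage of the β-hydroxy ketone.

Step 15
Reactants: 21 acrylate ester
Product: 22 unsaturated spirolactone (rings B, C, D; 5,6-dihydro-2H-pyran-2-one with C9=C10, spiro at C16)
Conditions: second-generation Hoveyda–Grubbs catalyst RuCl2(H2IMes)(=CH-C6H4-2-OiPr) (10 mol %), toluene (5 mM), 80 °C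
Reagents that add atoms: none
Why: Ring-closing metathesis of the acrylate with the neopentyl vinyl group closes the six-membered α,β-unsaturated lactone (ring B) with loss of ethene; heat and the phosphine-free ruthenium carbene are chosen for the hindered, electron-poor alkene pair.

Step 16
Reactants: 22 unsaturated spirolactone; 23 2-(3-chloropropyl)-2-methyl-1,3-dioxolane
Product: 25 Mannich base (C9 carries the 3-(2-methyl-1,3-dioxolan-2-yl)propyl chain and C10 carries CH2NMe2), via silyl ketene acetal 24 (not isolated)
Conditions: 23, Mg, THF, reflux; CuBr·SMe2, THF, –78 °C; Me3SiCl, then 22, –78 to –30 °C; Me2N=CH2 I, CH2Cl2, –30 °C to rt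
Reagents that add atoms: Eschenmoser's salt, C=[N+](C)C.[I-]; chlorotrimethylsilane, C[Si](C)(C)Cl (in 24 only)
Why: Silyl-chloride-accelerated organocopper conjugate addition followed by Mannich capture of the regiodefined silyl ketene acetal: in the favoured half-chair of ring B the bulky C23 branch stands pseudo-axial (this keeps H9 away from C22H2), so C8 is delivered to C9 on the opposite face, syn to C17, which sets C9, while the soft copper reagent leaves the hindered C17 ketone untouched and C10 needs no control because it becomes sp2 in step 17.

Step 17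
Reactants: 25 Mannich base
Product: 27 α-methylene lactone ketal (C10=C11H2), via ammonium iodide 26 (not isolated)
Conditions: MeI, CH2Cl2–Et2O, rt; then satd aq. NaHCO3, CH2Cl2, rt
Reagents that add atoms: iodomethane, CI (in 26 only)
Why: Exhaustive methylation and Hofmann-type β-elimination of the Mannich base is the classical α-methylenation of lactones and avoids any strong base that would touch the more acidic C19 position.

Step 18
Reactants: 27 α-methylene lactone ketal
Product: 28 keto α-methylene lactone (C9 carries a 4-oxopentyl chain)
Conditions: 1 M HCl, THF, rt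
Reagents that add atoms: water, O
Why: Mild acid hydrolysis of the dioxolane frees the methyl ketone; lactone, cyclic ether and exocyclic alkene are stable to dilute acid.

Step 19
Reactants: 28 keto α-methylene lactone
Product: 29 tetracyclic methyl ketone (rings A to D; acetyl on C6 equatorial, A/B cis-fused)
Conditions: KOtBu (20 mol %), tBuOH–THF, 0 °C
Reagents that add atoms: none
Why: Intramolecular Michael addition (6-endo-trig, enolate exo) under equilibrating catalytic base: only the C6 enolate can reach C11 in a chair-like array from the axial C8 chain, the acetyl group settles equatorial (sets C6), and protonation at C10 gives the cis A/B fusion because the trans isomer would force C8 anti to C15 and into C22H2 of ring D.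

Step 20
Reactants: 29 tetracyclic methyl ketone
Product: 31 terminal enol triflate (C2(OTf)=C1H2 on C6), via potassium enolate 30 (not isolated)
Conditions: KN(SiMe3)2 (1.05 equiv), THF, –78 °C; PhNTf2, –78 to 0 °C
Reagents that add atoms: N-phenylbis(trifluoromethanesulfonimide), O=S(=O)(C(F)(F)F)N(c1ccccc1)S(=O)(=O)C(F)(F)F; potassium bis(trimethylsilyl)amide, C[Si](C)(C)[N-][Si](C)(C)C.[K+] (in 30 only)
Why: Kinetic deprotonation at the exposed methyl group with a bulky amide base and O-triflation give the terminal enol triflate; the competing C19–H is shielded by the syn-axial C15 and C24-methyl groups and the lactone C10–H is less acidic, so C6 and C10 are not disturbed.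

Step 21
Reactants: 31 terminal enol triflate
Product: 32 target acid CNP0268721.1
Conditions: Pd(OAc)2 (5 mol %), dppf [Fe(C5H4PPh2)2] (10 mol %), CO (1 atm), H2O, Et3N, DMF, 50 °C
Reagents that add atoms: carbon monoxide, [C-]#[O+]; water, O
Why: Palladium-catalysed hydroxycarbonylation of the vinyl triflate (oxidative addition to zerovalent palladium, CO insertion, hydrolysis of the acyl complex) installs C3 and gives the 2-substituted acrylic acid directly, without an ester hydrolysis that would endanger the lactone.

Compound list
1 | methyl acetoacetate | CC(=O)CC(=O)OC | starting material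
2 | methyl 3-(trimethylsilyloxy)but-2-enoate (E/Z mixture) | COC(=O)C=C(C)O[Si](C)(C)C | intermediate
3 | lithium dienolate of 2 | [Li+].[O-]C(OC)=CC(=C)O[Si](C)(C)C | intermediate
4 | 1-methoxy-1,3-bis(trimethylsilyloxy)buta-1,3-diene | COC(O[Si](C)(C)C)=CC(=C)O[Si](C)(C)C | intermediate
5 | methacrolein | CC(=C)C=O | starting material
6 | methyl (5S)-6-methyl-3,5-bis(trimethylsilyloxy)hepta-2,6-dienoate | C=C(C)[C@@H](O[Si](C)(C)C)CC(O[Si](C)(C)C)=CC(=O)OC | intermediate
7 | methyl (5S)-5-hydroxy-6-methyl-3-oxohept-6-enoate | C=C(C)[C@@H](O)CC(=O)CC(=O)OC | intermediate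
8 | methyl (5S)-5-(tert-butyldimethylsilyloxy)-6-methyl-3-oxohept-6-enoate | C=C(C)[C@@H](O[Si](C)(C)C(C)(C)C)CC(=O)CC(=O)OC | intermediate
9 | benzyloxyacetaldehyde | O=CCOCc1ccccc1 | starting material
10 | methyl (2Z,5S)-2-[2-(benzyloxy)ethylidene]-5-(tert-butyldimethylsilyloxy)-6-methyl-3-oxohept-6-enoate | C=C(C)[C@@H](O[Si](C)(C)C(C)(C)C)CC(=O)/C(C(=O)OC)=C/COCc1ccccc1 | intermediate
11 | ring C β-keto ester, silyloxy and benzyloxymethyl cis, C16 labile | COC(=O)[C@H]1C(=O)C[C@H](O[Si](C)(C)C(C)(C)C)C(C)(C)[C@@H]1COCc2ccccc2 | intermediate
12 | hydroxy keto ester (debenzylated 11) | COC(=O)[C@H]1C(=O)C[C@H](O[Si](C)(C)C(C)(C)C)C(C)(C)[C@@H]1CO | intermediate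
13 | cis-fused keto γ-lactone | O=C1OC[C@H]2C(C)(C)[C@@H](O[Si](C)(C)C(C)(C)C)CC(=O)[C@@H]12 | intermediate
14 | 7a-(hydroxymethyl) keto γ-lactone | O=C1OC[C@H]2C(C)(C)[C@@H](O[Si](C)(C)C(C)(C)C)CC(=O)[C@@]12CO | intermediate
15 | pivalate of 14 | O=C1OC[C@H]2C(C)(C)[C@@H](O[Si](C)(C)C(C)(C)C)CC(=O)[C@@]12COC(=O)C(C)(C)C | intermediate
16 | enone γ-lactone pivalate | O=C1OC[C@H]2C(C)(C)C=CC(=O)[C@@]12COC(=O)C(C)(C)C | intermediate
17 | lactol triol (mixture at C9 and C17) | OC1OC[C@H]2C(C)(C)C=CC(O)[C@@]12CO | intermediate
18 | vinyl triol (mixture at C17) | C=C[C@]1(CO)C(O)C=CC(C)(C)[C@@H]1CO | intermediate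
19 | hydroxy enone 5,6-bis(hydroxymethyl)-4,4-dimethyl-6-vinylcyclohex-2-enone | C=C[C@]1(CO)C(=O)C=CC(C)(C)[C@@H]1CO | intermediate
20 | 2-(hydroxymethyl)-8,8-dimethyl-2-vinyl-6-oxabicyclo[3.2.1]octan-3-one | C=C[C@]1(CO)C(=O)C[C@@H]2OC[C@H]1C2(C)C | intermediate
21 | acrylate ester of 20 | C=CC(=O)OC[C@@]1(C=C)C(=O)C[C@@H]2OC[C@H]1C2(C)C | intermediate
22 | unsaturated spirolactone (rings B, C, D) | O=C1OC[C@@]2(C=C1)C(=O)C[C@@H]3OC[C@H]2C3(C)C | intermediate
23 | 2-(3-chloropropyl)-2-methyl-1,3-dioxolane | CC1(CCCCl)OCCO1 | starting material
24 | trimethylsilyl ketene acetal of the C9-alkylated lactone | C[Si](C)(C)OC1=C[C@@H](CCCC4(C)OCCO4)[C@]2(CO1)C(=O)C[C@@H]3OC[C@H]2C3(C)C | intermediate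
25 | Mannich base (mixture at C10) | O=C1OC[C@@]2([C@H](CCCC4(C)OCCO4)C1CN(C)C)C(=O)C[C@@H]3OC[C@H]2C3(C)C | intermediate
26 | trimethylammonium iodide of 25 | O=C1OC[C@@]2([C@H](CCCC4(C)OCCO4)C1C[N+](C)(C)C)C(=O)C[C@@H]3OC[C@H]2C3(C)C.[I-] | intermediate
27 | α-methylene lactone ketal | O=C1OC[C@@]2([C@H](CCCC4(C)OCCO4)C1=C)C(=O)C[C@@H]3OC[C@H]2C3(C)C | intermediate
28 | keto α-methylene lactone | O=C1OC[C@@]2([C@H](CCCC(C)=O)C1=C)C(=O)C[C@@H]3OC[C@H]2C3(C)C | intermediate
29 | tetracyclic methyl ketone | CC(=O)[C@@H]1CC[C@@H]2[C@H](C1)C(=O)OC[C@]21C(=O)C[C@@H]2OC[C@H]1C2(C)C | intermediate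
30 | potassium enolate of 29 (terminal) | [K+].[O-]C(=C)[C@@H]1CC[C@@H]2[C@H](C1)C(=O)OC[C@]21C(=O)C[C@@H]2OC[C@H]1C2(C)C | intermediate
31 | terminal enol triflate | C=C(OS(=O)(=O)C(F)(F)F)[C@@H]1CC[C@@H]2[C@H](C1)C(=O)OC[C@]21C(=O)C[C@@H]2OC[C@H]1C2(C)C | intermediate
32 | CNP0268721.1 (6R,9R,10S,16S,20S,23S in the numbering used here) | C=C(C(=O)O)[C@@H]1CC[C@@H]2[C@H](C1)C(=O)OC[C@]21C(=O)C[C@@H]2OC[C@H]1C2(C)C | target

Total step count: 21. Longest linear sequence: 21 steps (1 to 32); 5, 9 and 23 are bought and enter directly.

Steps most likely to fail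

Step 6. Hydrogen-atom transfer to the doubly activated alkene, or hydride reduction of it, may consume the acceptor before cyclisation. E/Z scrambling of the acceptor at 60 °C may also erode the 1,3-cis selectivity. The fallback sets out from 8 and generates the same C24 radical by halogen abstraction instead of hydrogen-atom transfer. Dry HBr in CH2Cl2 at –78 °C adds in the Markovnikov sense to the isopropenyl group to give the tertiary bromide F1. Knoevenagel condensation with 9 under TiCl4 and pyridine in THF at 0 °C (no nucleophilic amine, which spares the bromide) gives the Z bromo alkylidene keto ester F2. Treatment with (Me3Si)3SiH, Et3B and air in toluene at –40 °C closes ring C by the classical silane-mediated Giese cyclisation and returns to the route at 11. No metal hydride is present, and the low temperature gives the chair preference more weight.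

Step 16. Slow addition at C9, next to the spiro centre, may allow attack of the organometal on the C17 ketone, or loss of the silyl ketene acetal before Mannich capture. The fallback sets out from 22 and annulates ring A under neutral thermal conditions.
- Heating with 2-(trimethylsilyloxy)buta-1,3-diene (toluene, BHT, 170 °C, sealed tube) should give, anti to C23 and with cis fusion, the Diels–Alder adduct F3. The para rule places the siloxy carbon at C7 and the nucleophilic enol carbon at C6.
- C-acylation with acetyl chloride and ZnCl2 gives the β-diketone F4.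
- NaH and PhNTf2 give the ring enol triflate F5.
- Pd(OAc)2, PPh3, HCO2H and Bu3N remove the C7 oxygen to give the acetylcyclohexene F6.
- Hydrogenation over Pd/C followed by equilibration of C6 with DBU returns to the route at 29.

Step 19. Base-induced migration of the exocyclic alkene into ring B, or reversible aldol addition of the enolate to C17, may outrun the 6-endo closure. The fallback sets out from 28 and replaces the enolate by a neutral nucleophile. Me3SiCl, NaI and Et3N in MeCN give the internal (thermodynamic) silyl enol ether F7. TiCl4 in CH2Cl2 at –78 °C then activates the lactone carbonyl for an intramolecular Mukaiyama–Michael addition. Aqueous work-up and brief DBU equilibration return to the route at 29.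

Further compounds
F1 | step 6 | methyl (5S)-6-bromo-5-(tert-butyldimethylsilyloxy)-6-methyl-3-oxoheptanoate | CC(C)(Br)[C@@H](O[Si](C)(C)C(C)(C)C)CC(=O)CC(=O)OC
F2 | step 6 | methyl (2Z,5S)-2-[2-(benzyloxy)ethylidene]-6-bromo-5-(tert-butyldimethylsilyloxy)-6-methyl-3-oxoheptanoate | CC(C)(Br)[C@@H](O[Si](C)(C)C(C)(C)C)CC(=O)/C(C(=O)OC)=C/COCc1ccccc1
F3 | step 16 | cis-fused Diels–Alder adduct, trimethylsilyl enol ether C7(OSiMe3)=C6 | C1=C(O[Si](C)(C)C)C[C@@H]2[C@H](C1)C(=O)OC[C@]21C(=O)C[C@@H]2OC[C@H]1C2(C)C
F4 | step 16 | 6-acetyl-7-oxo tetracycle (β-diketone, C6 labile) | CC(=O)C1C(=O)C[C@@H]2[C@H](C1)C(=O)OC[C@]21C(=O)C[C@@H]2OC[C@H]1C2(C)C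
F5 | step 16 | ring enol triflate C7(OTf)=C6(acetyl) | CC(=O)C1=C(OS(=O)(=O)C(F)(F)F)C[C@@H]2[C@H](C1)C(=O)OC[C@]21C(=O)C[C@@H]2OC[C@H]1C2(C)C
F6 | step 16 | acetylcyclohexene C7H=C6(acetyl) | CC(=O)C1=CC[C@@H]2[C@H](C1)C(=O)OC[C@]21C(=O)C[C@@H]2OC[C@H]1C2(C)C
F7 | step 19 | (Z)-trimethylsilyl enol ether C2(OSiMe3)=C6H of 28 | O=C1OC[C@@]2([C@H](CC/C=C(/C)O[Si](C)(C)C)C1=C)C(=O)C[C@@H]3OC[C@H]2C3(C)C
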